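**Retrosynthetic overview**

1. The catechol is unmasked last. Before that, ring B (the 2H-pyran: C1, O2, C3, C4, C4a, C8a) and the whole (E)-acrylic acid chain are removed together by cutting C4–C4a and O2–C3. This leaves a ring A enol triflate that carries the C1 hydroxymethyl group, and (E)-pent-2-en-4-ynoic acid.
2. Enabling feature: the C8 ketone of ring A makes C4a the β-carbon of an enone. C4a is therefore available as the enol triflate of a cyclohexane-1,3-dione, with the C1 hydroxyl cis to it on C8a. After alkynylation, C3 is the δ-carbon of the C8=O/C8a=C4a/C4≡C3 dienynone, which directs O2 to C3 (6-endo).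
3. Ring A comes intact from (S)-carvone: ketone = C8, methyl-bearing carbon = C7, α-methylene = C8a (aldol with formaldehyde gives C1), isopropenyl carbon = C4a (Criegee rearrangement, then oxidation to the 1,3-dione).
4. C6 and C7 are set by nucleophilic epoxidation of carvone anti to the isopropenyl group, then SN2 opening of the epoxide at C6 by the caesium salt of the MOM-protected aryl acid. This installs the hindered benzoate by alkylation and gives the trans ketol ester.
5. Order of rings: the arene and ring A are bought; ring B is the only ring made, in the key step, one step before the end.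

Key step: step 16

Remark: isochromene numbering of the target (C1, O2, C3, C4, C4a, C5 to C8, C8a) is used for all ring A intermediates. The intermediates between hydroxymethylation and the 1,3-dione are carried as mixtures of C8a epimers; this centre becomes sp2 at the dione.

**Route**

Step 1
Reactants: 1 2,3,4-trimethoxy-6-methylbenzaldehyde
Product: 2 2,3,4-trihydroxy-6-methylbenzaldehyde
Conditions: BBr3 (3.5 equiv), CH2Cl2, −78 °C to rt; then H2O
Reagents that add atoms: none
Why: Lewis acid-mediated cleavage of all three aryl methyl ethers by BBr3 proceeds through aryloxyboranes that hydrolyse on work-up, and the aldehyde is inert to the reagent.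

Step 2
Reactants: 2 2,3,4-trihydroxy-6-methylbenzaldehyde
Product: 3 2-hydroxy-3,4-bis(methoxymethoxy)-6-methylbenzaldehyde
Conditions: MOMCl (2.1 equiv), iPr2NEt, CH2Cl2, 0 °C
Reagents that add atoms: chloromethyl methyl ether, COCCl
Why: Williamson-type O-alkylation should be chemoselective because the C2 phenol is held in a hydrogen bond to the ortho formyl group and is the least nucleophilic hydroxyl, so two equivalents of MOMCl cap only O3 and O4.

Step 3
Reactants: 3 2-hydroxy-3,4-bis(methoxymethoxy)-6-methylbenzaldehyde
Product: 4 2-methoxy-3,4-bis(methoxymethoxy)-6-methylbenzaldehyde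
Conditions: MeI, K2CO3, DMF, 40 °C
Reagents that add atoms: iodomethane, CI
Why: Williamson etherification of the remaining chelated phenol with MeI and carbonate in a dipolar aprotic solvent is standard and leaves the MOM acetals untouched.

Step 4
Reactants: 4 2-methoxy-3,4-bis(methoxymethoxy)-6-methylbenzaldehyde
Product: 5 2-methoxy-3,4-bis(methoxymethoxy)-6-methylbenzoic acid
Conditions: NaClO2, NaH2PO4, 2-methyl-2-butene, t-BuOH/H2O, rt
Reagents that add atoms: sodium chlorite, [Na+].[O-]Cl=O
Why: Pinnick oxidation converts the hindered, electron-rich aldehyde to the acid at buffered pH while 2-methyl-2-butene scavenges hypochlorous acid, so the arene and the MOM ethers should survive.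

Step 5
Reactants: 6 3-(trimethylsilyl)prop-2-ynal
Product: 7 ethyl (E)-5-(trimethylsilyl)pent-2-en-4-ynoate
Conditions: (EtO)2P(O)CH2CO2Et, NaH, THF, 0 °C
Reagents that add atoms: triethyl phosphonoacetate, CCOC(=O)CP(=O)(OCC)OCC
Why: Horner–Wadsworth–Emmons olefination of the ynal with the stabilised phosphonate anion should give the (E)-enoate through the thermodynamically favoured anti oxaphosphetane.

Step 6
Reactants: 7 ethyl (E)-5-(trimethylsilyl)pent-2-en-4-ynoate
Product: 8 (E)-pent-2-en-4-ynoic acid
Conditions: LiOH, THF/H2O, 0 °C to rt; then 1 M HCl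
Reagents that add atoms: lithium hydroxide, [Li+].[OH-]
Why: Saponification of the ethyl ester and hydroxide-induced protodesilylation of the alkynylsilane occur in the same operation and do not touch the (E)-alkene.

Step 7
Reactants: 9 (S)-(+)-carvone
Product: 10 trans-carvone oxide
Conditions: 30% aq H2O2, NaOH (cat.), MeOH, 0 °C
Reagents that add atoms: hydrogen peroxide, OO
Why: Weitz–Scheffer nucleophilic epoxidation delivers hydroperoxide to the enone β-carbon anti to the isopropenyl group, so both new stereocentres (C6 and C7 of the target) are set by the resident stereocentre.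

Step 8
Reactants: 10 trans-carvone oxide; 5 2-methoxy-3,4-bis(methoxymethoxy)-6-methylbenzoic acid
Product: 11 trans ketol benzoate
Conditions: Cs2CO3 (0.3 equiv), DMF, 80 °C
Reagents that add atoms: none
Why: SN2 opening of the epoxide by the caesium carboxylate should occur at the secondary carbon C6 (the tertiary α-keto carbon C7 is closed to backside attack) with inversion, which sets the trans relationship of the ester and the retained tertiary alcohol and avoids acyl substitution at the di-ortho-substituted benzoyl carbon.

Step 9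
Reactants: 11 trans ketol benzoate
Product: 13 hydroxymethyl ketone, via dilithium enolate alkoxide 12 (not isolated)
Conditions: LiN(SiMe3)2 (2.1 equiv), THF, −78 °C; CH2O (gas, from cracked paraformaldehyde), −78 °C; AcOH
Reagents that add atoms: formaldehyde, C=O
Why: Aldol hydroxymethylation is regiospecific because the ketone can enolise only towards C8a (C7 is quaternary), the amide base is too weak to metalate the ortho-toluate methyl group, and the configuration of the new centre is irrelevant since C8a later becomes sp2.

Step 10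
Reactants: 13 hydroxymethyl ketone
Product: 14 bis(triethylsilyl) ether
Conditions: Et3SiOTf (2.6 equiv), 2,6-lutidine, CH2Cl2, −78 to 0 °C
Reagents that add atoms: triethylsilyl trifluoromethanesulfonate, CC[Si](CC)(CC)OS(=O)(=O)C(F)(F)F
Why: Silylation with a silyl triflate and a hindered pyridine base caps the primary and the hindered tertiary hydroxyl in one operation without enolising the ketone, which protects both from acetylation and oxidation in the next steps.

Step 11
Reactants: 14 bis(triethylsilyl) ether
Product: 16 C4a acetate, via methoxy hydroperoxide 15 (not isolated)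
Conditions: O3, CH2Cl2/MeOH (4:1), −78 °C; then Ac2O, Et3N, 4-(dimethylamino)pyridine (cat.), 0 °C to rt
Reagents that add atoms: ozone, [O-][O+]=O; methanol, CO
Why: Ozonolysis in methanol gives the α-methoxy hydroperoxide, whose peracetate undergoes Criegee rearrangement with migration of the ring carbon C4a with retention, and demethylation of the resulting dioxacarbenium ion by acetate leaves the former isopropenyl carbons as the acetate on C4a.

Step 12
Reactants: 16 C4a acetate
Product: 17 β-hydroxy ketone
Conditions: Candida antarctica lipase B (immobilised), n-BuOH, MTBE, 35 °C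
Reagents that add atoms: none
Why: Lipase (serine hydrolase) alcoholysis removes the secondary acetate at neutral pH, which avoids the E1cB loss of acetate that a basic methanolysis would cause in this β-acetoxy ketone and leaves the hindered benzoate and the silyl ethers alone.

Step 13
Reactants: 17 β-hydroxy ketone
Product: 18 1,3-dione (enol form)
Conditions: Dess–Martin periodinane, NaHCO3, CH2Cl2, 0 °C to rt
Reagents that add atoms: none
Why: Dess–Martin oxidation of the β-hydroxy ketone under buffered, non-basic conditions gives the 2-substituted cyclohexane-1,3-dione, which removes the C4a and C8a stereocentres and is best carried forward without storage.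

Step 14
Reactants: 18 1,3-dione (enol form)
Product: 19 enol triflate
Conditions: PhNTf2, Et3N, 4-(dimethylamino)pyridine (cat.), CH2Cl2, 0 °C to rt
Reagents that add atoms: N-phenylbis(trifluoromethanesulfonimide), O=S(=O)(N(c1ccccc1)S(=O)(=O)C(F)(F)F)C(F)(F)F
Why: O-sulfonylation of the dione enolate should take place at the oxygen on C4a, which is flanked by the C5 methylene, and not at O8, which is shielded by the quaternary C7 with its methyl and triethylsilyloxy groups, giving the β-triflyloxy enone with the ketone at C8.

Step 15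
Reactants: 19 enol triflate
Product: 20 diol triflate
Conditions: HF·pyridine, pyridine, THF, 0 °C to rt
Reagents that add atoms: none
Why: Buffered fluoride desilylation removes both triethylsilyl ethers, while the vinyl triflate, the MOM acetals and the benzoate are stable to HF·pyridine.

Step 16
Reactants: 20 diol triflate; 8 (E)-pent-2-en-4-ynoic acid
Product: 22 bis-MOM ether of the target, via ynenone 21 (not isolated)
Conditions: Pd(PPh3)2Cl2 (5 mol %), CuI (10 mol %), iPr2NEt (4 equiv), degassed DMF, rt then 45 °C; pH 3 work-up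
Reagents that add atoms: none
Why: Zerovalent palladium inserts into the C4a–OTf bond of the β-triflyloxy enone, the copper acetylide of 8 (present as its ammonium carboxylate) transmetalates, and reductive elimination forms C4–C4a to give ynenone 21; the C1 hydroxyl, held cis to the alkyne on the C8a=C4a double bond, then adds across the alkyne at C3 with amine and CuI assistance, and protonation at C4 completes the O2–C3 bond. The closest known reaction type is the one-pot Sonogashira coupling–hydroalkoxylation (heteroannulation) of 2-halobenzyl and (Z)-3-haloallyl alcohols with terminal alkynes, which gives 1H-isochromenes, isobenzofurans and furans. Ring B is the only ring closed, and it closes in the 6-endo-dig mode (O2 onto C3). No stereocentre is created, and C6 and C7 are not epimerisable under amine base (C7 is quaternary, C6 is not α to a carbonyl). The selectivity needed is 6-endo over 5-exo closure (attack on C4, which would lead on to a furan); it should be secured because C3 is the δ-carbon of the C8=O/C8a=C4a/C4≡C3 dienynone (vinylogous oxa-Michael polarity), because the side chain is a carboxylate under the reaction conditions and so offers no competing acceptor that would polarise the alkyne towards C4, because the alcohol is primary, and because only the 6-endo product is the fully conjugated vinylogous ester. Chemoselectivity rests on the vinyl triflate being the only bond that reacts with zerovalent palladium at room temperature, while the MOM ethers, the hindered benzoate, the tertiary ketol and the (E)-alkene are inert.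

Step 17
Reactants: 22 bis-MOM ether of the target
Product: 23 CNP0446308.4
Conditions: TFA/CH2Cl2 (1:5), H2O (5 equiv), 0 °C to rt
Reagents that add atoms: none
Why: Acid-catalysed cleavage of the two aryl MOM acetals through oxocarbenium ions releases the catechol, and the vinylogous ester, the tertiary ketol, the benzoate and the acrylic acid should tolerate brief exposure to TFA.

**Compound list**

1 | 2,3,4-trimethoxy-6-methylbenzaldehyde | O=Cc1c(C)cc(OC)c(OC)c1OC | starting material
2 | 2,3,4-trihydroxy-6-methylbenzaldehyde | O=Cc1c(C)cc(O)c(O)c1O | intermediate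
3 | 2-hydroxy-3,4-bis(methoxymethoxy)-6-methylbenzaldehyde | O=Cc1c(C)cc(OCOC)c(OCOC)c1O | intermediate
4 | 2-methoxy-3,4-bis(methoxymethoxy)-6-methylbenzaldehyde | O=Cc1c(C)cc(OCOC)c(OCOC)c1OC | intermediate
5 | 2-methoxy-3,4-bis(methoxymethoxy)-6-methylbenzoic acid | OC(=O)c1c(C)cc(OCOC)c(OCOC)c1OC | intermediate
6 | 3-(trimethylsilyl)prop-2-ynal | C[Si](C)(C)C#CC=O | starting material
7 | ethyl (E)-5-(trimethylsilyl)pent-2-en-4-ynoate | CCOC(=O)/C=C/C#C[Si](C)(C)C | intermediate
8 | (E)-pent-2-en-4-ynoic acid | OC(=O)/C=C/C#C | intermediate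
9 | (S)-(+)-carvone | CC(=C)[C@H]1CC=C(C)C(=O)C1 | starting material
10 | (1S,4S,6S)-1-methyl-4-(prop-1-en-2-yl)-7-oxabicyclo[4.1.0]heptan-2-one (epoxide anti to isopropenyl) | O1[C@H]2C[C@H](C(C)=C)CC(=O)[C@@]12C | intermediate
11 | (1R,2S,5S)-2-hydroxy-2-methyl-3-oxo-5-(prop-1-en-2-yl)cyclohexyl 2-methoxy-3,4-bis(methoxymethoxy)-6-methylbenzoate | COCOc1cc(C)c(C(=O)O[C@@H]2C[C@H](C(C)=C)CC(=O)[C@@]2(C)O)c(OC)c1OCOC | intermediate
12 | dilithium enolate alkoxide of 11 (enolate towards C8a, lithium alkoxide at C7) | COCOc1cc(C)c(C(=O)O[C@@H]2C[C@H](C(C)=C)C=C(O[Li])[C@@]2(C)O[Li])c(OC)c1OCOC | intermediate (not isolated)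
13 | (1R,2S,5S)-2-hydroxy-4-(hydroxymethyl)-2-methyl-3-oxo-5-(prop-1-en-2-yl)cyclohexyl 2-methoxy-3,4-bis(methoxymethoxy)-6-methylbenzoate, epimers at C4 of the cyclohexyl ring (C8a) | COCOc1cc(C)c(C(=O)O[C@@H]2C[C@H](C(C)=C)C(CO)C(=O)[C@@]2(C)O)c(OC)c1OCOC | intermediate
14 | (1R,2S,5S)-2-methyl-3-oxo-5-(prop-1-en-2-yl)-2-(triethylsilyloxy)-4-[(triethylsilyloxy)methyl]cyclohexyl 2-methoxy-3,4-bis(methoxymethoxy)-6-methylbenzoate, epimers at C4 | COCOc1cc(C)c(C(=O)O[C@@H]2C[C@H](C(C)=C)C(CO[Si](CC)(CC)CC)C(=O)[C@@]2(C)O[Si](CC)(CC)CC)c(OC)c1OCOC | intermediate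
15 | α-methoxy hydroperoxide of 14 (isopropenyl replaced by C(CH3)(OCH3)OOH, both configurations at that carbon) | COCOc1cc(C)c(C(=O)O[C@@H]2C[C@H](C(C)(OC)OO)C(CO[Si](CC)(CC)CC)C(=O)[C@@]2(C)O[Si](CC)(CC)CC)c(OC)c1OCOC | intermediate (not isolated)
16 | (1R,2S,5S)-5-acetoxy-2-methyl-3-oxo-2-(triethylsilyloxy)-4-[(triethylsilyloxy)methyl]cyclohexyl 2-methoxy-3,4-bis(methoxymethoxy)-6-methylbenzoate, acetoxy cis to the aroyloxy group, epimers at C4 | COCOc1cc(C)c(C(=O)O[C@@H]2C[C@H](OC(C)=O)C(CO[Si](CC)(CC)CC)C(=O)[C@@]2(C)O[Si](CC)(CC)CC)c(OC)c1OCOC | intermediate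
17 | (1R,2S,5S)-5-hydroxy-2-methyl-3-oxo-2-(triethylsilyloxy)-4-[(triethylsilyloxy)methyl]cyclohexyl 2-methoxy-3,4-bis(methoxymethoxy)-6-methylbenzoate, epimers at C4 | COCOc1cc(C)c(C(=O)O[C@@H]2C[C@H](O)C(CO[Si](CC)(CC)CC)C(=O)[C@@]2(C)O[Si](CC)(CC)CC)c(OC)c1OCOC | intermediate
18 | (1R,2S)-5-hydroxy-2-methyl-3-oxo-2-(triethylsilyloxy)-4-[(triethylsilyloxy)methyl]cyclohex-4-en-1-yl 2-methoxy-3,4-bis(methoxymethoxy)-6-methylbenzoate (enol form of the 1,3-dione) | COCOc1cc(C)c(C(=O)O[C@@H]2CC(O)=C(CO[Si](CC)(CC)CC)C(=O)[C@@]2(C)O[Si](CC)(CC)CC)c(OC)c1OCOC | intermediate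
19 | (1R,2S)-2-methyl-3-oxo-2-(triethylsilyloxy)-4-[(triethylsilyloxy)methyl]-5-(trifluoromethanesulfonyloxy)cyclohex-4-en-1-yl 2-methoxy-3,4-bis(methoxymethoxy)-6-methylbenzoate | COCOc1cc(C)c(C(=O)O[C@@H]2CC(OS(=O)(=O)C(F)(F)F)=C(CO[Si](CC)(CC)CC)C(=O)[C@@]2(C)O[Si](CC)(CC)CC)c(OC)c1OCOC | intermediate
20 | (1R,2S)-2-hydroxy-4-(hydroxymethyl)-2-methyl-3-oxo-5-(trifluoromethanesulfonyloxy)cyclohex-4-en-1-yl 2-methoxy-3,4-bis(methoxymethoxy)-6-methylbenzoate | COCOc1cc(C)c(C(=O)O[C@@H]2CC(OS(=O)(=O)C(F)(F)F)=C(CO)C(=O)[C@@]2(C)O)c(OC)c1OCOC | intermediate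
21 | (2E)-5-{(4S,5R)-4-hydroxy-2-(hydroxymethyl)-5-[2-methoxy-3,4-bis(methoxymethoxy)-6-methylbenzoyloxy]-4-methyl-3-oxocyclohex-1-en-1-yl}pent-2-en-4-ynoic acid | COCOc1cc(C)c(C(=O)O[C@@H]2CC(C#C/C=C/C(=O)O)=C(CO)C(=O)[C@@]2(C)O)c(OC)c1OCOC | intermediate (not isolated)
22 | (2E)-3-{(6R,7S)-7-hydroxy-6-[2-methoxy-3,4-bis(methoxymethoxy)-6-methylbenzoyloxy]-7-methyl-8-oxo-5,6,7,8-tetrahydro-1H-isochromen-3-yl}prop-2-enoic acid | COCOc1cc(C)c(C(=O)O[C@@H]2CC3=C(COC(/C=C/C(=O)O)=C3)C(=O)[C@@]2(C)O)c(OC)c1OCOC | intermediate
23 | (2E)-3-[(6R,7S)-6-(3,4-dihydroxy-2-methoxy-6-methylbenzoyloxy)-7-hydroxy-7-methyl-8-oxo-5,6,7,8-tetrahydro-1H-isochromen-3-yl]prop-2-enoic acid (CNP0446308.4) | COc1c(O)c(O)cc(C)c1C(=O)O[C@@H]1CC2=C(COC(/C=C/C(=O)O)=C2)C(=O)[C@@]1(C)O | target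

**Step count and risks**

Total step count: 17. Longest linear sequence: 14 steps (steps 1 to 4, then 8 to 17).

Steps most likely to fail:

Step 16. The hydroxyl may close in the 5-exo-dig mode onto C4, followed by tautomerisation of the exocyclic enol ether to a furan, or the free carboxylate may slow the palladium/copper cycle. The fallback removes the acceptor from the alkyne during ring formation and builds the acrylate afterwards. It sets out from 20, which is coupled and cyclised under the same Pd(PPh3)2Cl2/CuI/iPr2NEt conditions with 3,3-diethoxyprop-1-yne to give the 3-(diethoxymethyl)-1H-isochromen-8-one F1. Mild hydrolysis (pyridinium p-toluenesulfonate, acetone/H2O) gives the 3-formyl pyran F2. Wittig olefination with tert-butyl (triphenylphosphoranylidene)acetate in CH2Cl2 gives the (E)-tert-butyl acrylate F3. TFA/CH2Cl2 then removes the tert-butyl ester and both MOM ethers together, and the fallback comes back to the route at 23.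

Step 8. Backside attack at C6 in the isopropenyl-equatorial half-chair must pass through a twist-boat, so the SN2 opening may be slow. This would allow base-mediated degradation of the epoxy ketone or misdirected attack at C7. The fallback replaces carboxylate alkylation by hydrolysis and acyl transfer. It sets out from 10, which is hydrolysed with catalytic HClO4 in THF/H2O; water attacks C6 because cation character at the α-keto carbon C7 is disfavoured, giving the trans-diol F4. In parallel, 5 is converted with 1-chloro-N,N,2-trimethylprop-1-en-1-amine under neutral conditions into the acid chloride F5. Acylation of the secondary hydroxyl of F4 with F5 (4-(dimethylamino)pyridine, Et3N, CH2Cl2, 40 °C; the tertiary hydroxyl does not react) brings the fallback back to the route at 11.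

Step 12. The β-acetoxy ketone may lose acetate by E1cB elimination through the C8 enolate, or the lipase may not accept the hindered acetate. The fallback avoids the acetate altogether by an oxodealkenylation. It sets out from 14, which is ozonised in MeOH at −78 °C and treated with FeSO4·7H2O and 2,2,6,6-tetramethylpiperidin-1-oxyl. β-Scission of the alkoxy radical and trapping of the C4a radical give the alkoxyamine F6. Oxidation of F6 with 3-chloroperbenzoic acid (1 equiv, CH2Cl2, 0 °C) gives the C4a ketone, so the fallback comes back to the route at 18 and bypasses 16 and 17.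

**Further compounds**

F1 | step 16 | (6R,7S)-3-(diethoxymethyl)-7-hydroxy-7-methyl-8-oxo-5,6,7,8-tetrahydro-1H-isochromen-6-yl 2-methoxy-3,4-bis(methoxymethoxy)-6-methylbenzoate | COCOc1cc(C)c(C(=O)O[C@@H]2CC3=C(COC(C(OCC)OCC)=C3)C(=O)[C@@]2(C)O)c(OC)c1OCOC
F2 | step 16 | (6R,7S)-3-formyl-7-hydroxy-7-methyl-8-oxo-5,6,7,8-tetrahydro-1H-isochromen-6-yl 2-methoxy-3,4-bis(methoxymethoxy)-6-methylbenzoate | COCOc1cc(C)c(C(=O)O[C@@H]2CC3=C(COC(C=O)=C3)C(=O)[C@@]2(C)O)c(OC)c1OCOC
F3 | step 16 | tert-butyl (2E)-3-{(6R,7S)-7-hydroxy-6-[2-methoxy-3,4-bis(methoxymethoxy)-6-methylbenzoyloxy]-7-methyl-8-oxo-5,6,7,8-tetrahydro-1H-isochromen-3-yl}prop-2-enoate | COCOc1cc(C)c(C(=O)O[C@@H]2CC3=C(COC(/C=C/C(=O)OC(C)(C)C)=C3)C(=O)[C@@]2(C)O)c(OC)c1OCOC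
F4 | step 8 | (2S,3R,5S)-2,3-dihydroxy-2-methyl-5-(prop-1-en-2-yl)cyclohexan-1-one | O[C@@H]1C[C@H](C(C)=C)CC(=O)[C@@]1(C)O
F5 | step 8 | 2-methoxy-3,4-bis(methoxymethoxy)-6-methylbenzoyl chloride | ClC(=O)c1c(C)cc(OCOC)c(OCOC)c1OC
F6 | step 12 | (1R,2S)-2-methyl-3-oxo-5-(2,2,6,6-tetramethylpiperidin-1-yloxy)-2-(triethylsilyloxy)-4-[(triethylsilyloxy)methyl]cyclohexyl 2-methoxy-3,4-bis(methoxymethoxy)-6-methylbenzoate, epimers at C4 and C5 | COCOc1cc(C)c(C(=O)O[C@@H]2CC(ON3C(C)(C)CCCC3(C)C)C(CO[Si](CC)(CC)CC)C(=O)[C@@]2(C)O[Si](CC)(CC)CC)c(OC)c1OCOC
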